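## Retrosynthetic overview

1. The target is reached from its tri-O-benzyl ether 17 by one global hydrogenolysis. Furanone numbering used in the text: O1, C2 (lactone C=O), C3 (enol carbon), C4 (aryl-bearing carbon), C5 (quaternary carbon).
2. Key disconnection: the furanone ring of 17 is cut at O1–C5 and at C3=C4. This is a formal [3+2] annulation of an O,C-dinucleophile (2-benzyloxy-phosphonoacetic acid 14, supplying O1–C2–C3) with a C,C-dielectrophile (α-chloro-β-keto ester 10, supplying C5–C4). It runs as carboxylate SN2 with inversion, then intramolecular Horner–Wadsworth–Emmons closure in the same flask.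
3. Enabling feature: C5 of the furanone ring sits between the ester carbonyl and C4. With C4 at the ketone level, C5 is the non-enolisable α-carbon of a β-keto ester, so a chloride there is SN2-active and configurationally stable. C3 lies α to the lactone carbonyl C2, where a phosphonate can be carried.
4. Chloride 10 comes from catalytic asymmetric chlorination of β-keto ester 9, itself made by reductive Knoevenagel union of aldehyde 5 with aroylacetate 7. Acid 14 comes from triethyl phosphonoacetate by diazo transfer, O–H insertion and saponification.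
5. Ring order: both benzene rings and the pyran ring are bought (chromene 1). The chroman stereocentre is set by Jacobsen epoxidation and benzylic hydrogenolysis. The furanone ring is formed last, in step 11.

Key step: step 11

Assumption: in step 7 the ligand antipode that delivers the (2S)-chloride is used; the sense of induction on this acyclic substrate has to be assigned before scale-up, and both antipodes of the ligand are accessible.

## Route

Step 1
Reactants: 1 2,2-dimethyl-2H-chromene-6-carbonitrile
Product: 2 (3S,4S)-3,4-epoxy-2,2-dimethylchromane-6-carbonitrile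
Conditions: (S,S)-(salen)MnCl [N,N'-bis(3,5-di-tert-butylsalicylidene)-1,2-cyclohexanediaminomanganese chloride, 3 mol %], aq NaOCl (pH 11.3), 4-phenylpyridine N-oxide, CH2Cl2, 0 °C
Reagents that add atoms: sodium hypochlorite, [Na+].[O-]Cl
Why: Jacobsen epoxidation of a cis-disubstituted aryl-conjugated 2,2-dimethylchromene, the best substrate class for this catalyst; the (S,S)-salen ligand should direct oxygen transfer to the alkene face that gives the (3S,4S)-epoxide (catalyst control).

Step 2
Reactants: 2 (3S,4S)-3,4-epoxy-2,2-dimethylchromane-6-carbonitrile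
Product: 3 (3S)-3-hydroxy-2,2-dimethylchromane-6-carbonitrile
Conditions: H2 (1 atm), 10 % Pd/C, EtOAc, rt, stopped when 2 is consumed
Reagents that add atoms: none
Why: Catalytic hydrogenolysis cleaves only the benzylic C4–O bond of the aryl epoxide, so C3 keeps its oxygen and its configuration (3S), while the aryl nitrile should be reduced far more slowly under neutral conditions.

Step 3
Reactants: 3 (3S)-3-hydroxy-2,2-dimethylchromane-6-carbonitrile
Product: 4 (3S)-3-(benzyloxy)-2,2-dimethylchromane-6-carbonitrile
Conditions: NaH, BnBr, Bu4NI (cat.), DMF, 0 °C to rt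
Reagents that add atoms: benzyl bromide, BrCc1ccccc1
Why: Williamson etherification of the hindered secondary alkoxide; no stereocentre is touched and the nitrile is inert.

Step 4
Reactants: 4 (3S)-3-(benzyloxy)-2,2-dimethylchromane-6-carbonitrile
Product: 5 (3S)-3-(benzyloxy)-2,2-dimethylchromane-6-carbaldehyde
Conditions: i-Bu2AlH (DIBAL-H), toluene, −78 °C; then 1 M aq HCl, 0 °C
Reagents that add atoms: water (work-up), O
Why: Half-reduction of the nitrile: single hydride addition gives an aluminium aldimine that is hydrolysed to the aldehyde on acidic work-up; the benzyl ether is inert.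

Step 5
Reactants: 6 1-[4-(benzyloxy)phenyl]ethan-1-one
Product: 7 methyl 3-[4-(benzyloxy)phenyl]-3-oxopropanoate
Conditions: NaH, dimethyl carbonate, toluene, reflux; then aq HCl
Reagents that add atoms: dimethyl carbonate, COC(=O)OC
Why: Crossed Claisen condensation of the methyl ketone enolate with dimethyl carbonate, driven by deprotonation of the β-keto ester formed.

Step 6
Reactants: 5 (3S)-3-(benzyloxy)-2,2-dimethylchromane-6-carbaldehyde; 7 methyl 3-[4-(benzyloxy)phenyl]-3-oxopropanoate
Product: 9 methyl 2-{[(3S)-3-(benzyloxy)-2,2-dimethylchroman-6-yl]methyl}-3-[4-(benzyloxy)phenyl]-3-oxopropanoate (both C2 epimers), via arylidene keto ester 8 (not isolated)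
Conditions: L-proline (20 mol %), Hantzsch ester (diethyl 2,6-dimethyl-1,4-dihydropyridine-3,5-dicarboxylate), EtOH, rt to 50 °C
Reagents that add atoms: none
Why: Amine-catalysed Knoevenagel condensation gives the doubly activated arylidene 8, which is reduced in the same flask by conjugate hydride transfer from the Hantzsch ester (organocatalytic reductive alkylation), which avoids a labile p-alkoxybenzyl halide and dialkylation; the new α-centre is labile and is left uncontrolled.

Step 7
Reactants: 9 methyl 2-{[(3S)-3-(benzyloxy)-2,2-dimethylchroman-6-yl]methyl}-3-[4-(benzyloxy)phenyl]-3-oxopropanoate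
Product: 10 methyl (2S)-2-{[(3S)-3-(benzyloxy)-2,2-dimethylchroman-6-yl]methyl}-3-[4-(benzyloxy)phenyl]-2-chloro-3-oxopropanoate
Conditions: NCS, Cu(OTf)2 (10 mol %), chiral spiro pyridyl-oxazoline ligand (SPYMOX, 11 mol %), 4 Å MS, toluene, 0 °C
Reagents that add atoms: N-chlorosuccinimide, O=C1CCC(=O)N1Cl
Why: Chiral Lewis-acid-catalysed electrophilic α-chlorination of a β-keto ester: bidentate chelation of the 1,3-dicarbonyl to divalent copper gives a planar enolate with one face shielded by the ligand, so NCS should chlorinate the open face and set C2 (S) under catalyst control, whichever epimer of 9 enters.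

Step 8
Reactants: 11 triethyl phosphonoacetate
Product: 12 ethyl 2-diazo-2-(diethoxyphosphoryl)acetate
Conditions: NaH, p-ABSA, THF, 0 °C to rt; aq NH4Cl
Reagents that add atoms: 4-acetamidobenzenesulfonyl azide (p-ABSA), CC(=O)Nc1ccc(cc1)S(=O)(=O)N=[N+]=[N-]
Why: Regitz diazo transfer to the sodium anion of the doubly activated methylene.

Step 9
Reactants: 12 ethyl 2-diazo-2-(diethoxyphosphoryl)acetate
Product: 13 ethyl 2-(benzyloxy)-2-(diethoxyphosphoryl)acetate (racemic)
Conditions: BnOH, Rh2(OAc)4 (1 mol %), toluene, 80 °C
Reagents that add atoms: benzyl alcohol, OCc1ccccc1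
Why: Rhodium carbenoid O–H insertion into benzyl alcohol, an established entry to 2-alkoxy-phosphonoacetates; the new centre is racemic and is destroyed in step 11.

Step 10
Reactants: 13 ethyl 2-(benzyloxy)-2-(diethoxyphosphoryl)acetate
Product: 14 2-(benzyloxy)-2-(diethoxyphosphoryl)acetic acid (racemic)
Conditions: LiOH·H2O (1.1 equiv), THF/H2O, 0 °C to rt; then 1 M HCl
Reagents that add atoms: lithium hydroxide, [Li+].[OH-]
Why: Selective saponification of the carboxylic ethyl ester; the diethyl phosphonate is inert to one equivalent of hydroxide at or below room temperature, and the O-benzyl group blocks phospha-Brook rearrangement.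

Step 11
Reactants: 10 methyl (2S)-2-{[(3S)-3-(benzyloxy)-2,2-dimethylchroman-6-yl]methyl}-3-[4-(benzyloxy)phenyl]-2-chloro-3-oxopropanoate; 14 2-(benzyloxy)-2-(diethoxyphosphoryl)acetic acid
Product: 17 methyl (2R)-4-(benzyloxy)-2-{[(3S)-3-(benzyloxy)-2,2-dimethylchroman-6-yl]methyl}-3-[4-(benzyloxy)phenyl]-5-oxo-2,5-dihydrofuran-2-carboxylate, via caesium carboxylate 15 (not isolated), via acyloxy keto ester 16 (not isolated)
Conditions: 14 (1.3 equiv), Cs2CO3 (0.5 equiv per 14), DMF, rt; add 10, 45 °C; then LiCl, DBU, 0 °C to rt
Reagents that add atoms: none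
Why: Proposed new method: the weakly basic caesium carboxylate 15 should displace chloride from the doubly carbonyl-activated, fully substituted carbon of 10 by backside SN2 attack (O1–C5), and the phosphonate carbanion then generated from 16 with LiCl/DBU adds to the non-enolisable aryl ketone and collapses through the oxaphosphetane to the C3=C4 bond; the closest known reactions are the invertive SN2 substitution of enantioenriched tertiary α-chloro-β-keto esters by azide, thiolate and fluoride, and the one-pot carboxylate alkylation/intramolecular Horner–Wadsworth–Emmons (or Knoevenagel) annulation of α-halo ketones to butenolides, which have not been combined with a carboxylate at such a centre. The furanone ring is closed by 5-exo-trig addition of the carbanion to the ketone followed by syn-elimination of diethyl phosphate, a formal [3+2] union of an O,C-dinucleophile with a C,C-dielectrophile. The C5 stereocentre (R) arises by Walden inversion of the (2S)-chloride, so it is substrate-controlled and stereospecific, and the alkene geometry is fixed by the ring. The step needs substitution to win over E2 loss of HCl towards the arylidene keto ester, and carbanion attack on the ketone to win over attack on the methyl ester. The low basicity of the α-alkoxy-phosphonoacetate carboxylate, the absence of excess carbonate during the substitution stage, and the higher electrophilicity of the ketone together with irreversible phosphate loss should secure both.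

Step 12
Reactants: 17 methyl (2R)-4-(benzyloxy)-2-{[(3S)-3-(benzyloxy)-2,2-dimethylchroman-6-yl]methyl}-3-[4-(benzyloxy)phenyl]-5-oxo-2,5-dihydrofuran-2-carboxylate
Product: 18 butyrolactone V
Conditions: H2 (1 atm), Pd(OH)2/C, EtOAc/MeOH, rt
Reagents that add atoms: none
Why: Catalytic hydrogenolysis of the aryl, enol and secondary alkyl benzyl ethers; the tetrasubstituted push–pull alkene of the furanone, the lactone and the methyl ester should be inert, and no stereocentre is touched.

## Compound list

1 | 2,2-dimethyl-2H-chromene-6-carbonitrile | CC1(C)C=Cc2cc(C#N)ccc2O1 | starting material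
2 | (3S,4S)-3,4-epoxy-2,2-dimethylchromane-6-carbonitrile (cis-fused epoxide) | CC1(C)Oc2ccc(C#N)cc2[C@@H]2O[C@H]12 | intermediate
3 | (3S)-3-hydroxy-2,2-dimethylchromane-6-carbonitrile | CC1(C)Oc2ccc(C#N)cc2C[C@@H]1O | intermediate
4 | (3S)-3-(benzyloxy)-2,2-dimethylchromane-6-carbonitrile | CC1(C)Oc2ccc(C#N)cc2C[C@@H]1OCc1ccccc1 | intermediate
5 | (3S)-3-(benzyloxy)-2,2-dimethylchromane-6-carbaldehyde | CC1(C)Oc2ccc(C=O)cc2C[C@@H]1OCc1ccccc1 | intermediate
6 | 1-[4-(benzyloxy)phenyl]ethan-1-one | CC(=O)c1ccc(OCc2ccccc2)cc1 | starting material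
7 | methyl 3-[4-(benzyloxy)phenyl]-3-oxopropanoate | COC(=O)CC(=O)c1ccc(OCc2ccccc2)cc1 | intermediate
8 | methyl 2-[4-(benzyloxy)benzoyl]-3-[(3S)-3-(benzyloxy)-2,2-dimethylchroman-6-yl]prop-2-enoate (E/Z mixture, not isolated) | COC(=O)C(=Cc1ccc2OC(C)(C)[C@@H](OCc3ccccc3)Cc2c1)C(=O)c1ccc(OCc2ccccc2)cc1 | intermediate
9 | methyl 2-{[(3S)-3-(benzyloxy)-2,2-dimethylchroman-6-yl]methyl}-3-[4-(benzyloxy)phenyl]-3-oxopropanoate (both C2 epimers) | COC(=O)C(Cc1ccc2OC(C)(C)[C@@H](OCc3ccccc3)Cc2c1)C(=O)c1ccc(OCc2ccccc2)cc1 | intermediate
10 | methyl (2S)-2-{[(3S)-3-(benzyloxy)-2,2-dimethylchroman-6-yl]methyl}-3-[4-(benzyloxy)phenyl]-2-chloro-3-oxopropanoate | COC(=O)[C@](Cl)(Cc1ccc2OC(C)(C)[C@@H](OCc3ccccc3)Cc2c1)C(=O)c1ccc(OCc2ccccc2)cc1 | intermediate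
11 | triethyl phosphonoacetate | CCOC(=O)CP(=O)(OCC)OCC | starting material
12 | ethyl 2-diazo-2-(diethoxyphosphoryl)acetate | CCOC(=O)C(=[N+]=[N-])P(=O)(OCC)OCC | intermediate
13 | ethyl 2-(benzyloxy)-2-(diethoxyphosphoryl)acetate (racemic) | CCOC(=O)C(OCc1ccccc1)P(=O)(OCC)OCC | intermediate
14 | 2-(benzyloxy)-2-(diethoxyphosphoryl)acetic acid (racemic) | OC(=O)C(OCc1ccccc1)P(=O)(OCC)OCC | intermediate
15 | caesium 2-(benzyloxy)-2-(diethoxyphosphoryl)acetate (not isolated) | [Cs+].[O-]C(=O)C(OCc1ccccc1)P(=O)(OCC)OCC | intermediate
16 | methyl (2R)-2-{[2-(benzyloxy)-2-(diethoxyphosphoryl)acetyl]oxy}-2-{[(3S)-3-(benzyloxy)-2,2-dimethylchroman-6-yl]methyl}-3-[4-(benzyloxy)phenyl]-3-oxopropanoate (epimers at the phosphonate carbon, not isolated) | COC(=O)[C@@](OC(=O)C(OCc1ccccc1)P(=O)(OCC)OCC)(Cc1ccc2OC(C)(C)[C@@H](OCc3ccccc3)Cc2c1)C(=O)c1ccc(OCc2ccccc2)cc1 | intermediate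
17 | methyl (2R)-4-(benzyloxy)-2-{[(3S)-3-(benzyloxy)-2,2-dimethylchroman-6-yl]methyl}-3-[4-(benzyloxy)phenyl]-5-oxo-2,5-dihydrofuran-2-carboxylate | COC(=O)[C@]1(Cc2ccc3c(c2)C[C@H](OCc2ccccc2)C(C)(C)O3)OC(=O)C(OCc2ccccc2)=C1c1ccc(OCc2ccccc2)cc1 | intermediate
18 | butyrolactone V, methyl (2R)-4-hydroxy-2-{[(3S)-3-hydroxy-2,2-dimethylchroman-6-yl]methyl}-3-(4-hydroxyphenyl)-5-oxo-2,5-dihydrofuran-2-carboxylate | COC(=O)[C@]1(Cc2ccc3c(c2)C[C@H](O)C(C)(C)O3)OC(=O)C(O)=C1c1ccc(O)cc1 | target

## Step count and risks

Total step count: 12.
Longest linear sequence: 8 steps (steps 1, 2, 3, 4, 6, 7, 11, 12).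

Steps most likely to fail:

1. Step 11. Substitution at the fully substituted carbon may be slow, so E2 loss of HCl or halophilic attack on chlorine could compete and lower conversion or erode the C5 configuration; the hindered ketone may also close slowly. The fallback uses known chemistry and sets out from 9. Catalytic asymmetric α-hydroxylation of the β-keto ester (chiral TiCl2(TADDOLato)(MeCN)2 Lewis acid, 3-(4-nitrophenyl)-2-(phenylsulfonyl)oxaziridine, CH2Cl2, ligand antipode chosen for 2R) should give methyl (2R)-2-{[(3S)-3-(benzyloxy)-2,2-dimethylchroman-6-yl]methyl}-3-[4-(benzyloxy)phenyl]-2-hydroxy-3-oxopropanoate F1. Steglich esterification of this tertiary alcohol with acid 14 (DCC, DMAP, CH2Cl2) then gives the acyloxy keto ester 16, now isolated. The fallback comes back to the route at 16, which is closed to 17 with LiCl/DBU as in the second stage of step 11. In this variant O1–C5 is made by electrophilic oxygen transfer and O1–C2 by acylation, both established for butenolide synthesis from tertiary α-ketols.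

2. Step 7. Facial selectivity may be poor on an acyclic methyl ester enolate that carries a large benzylic substituent. The fallback sets out from 9 and replaces catalyst control by separation with recycling. Unselective chlorination (NCS, cat. Et3N, CH2Cl2) should give 10 together with its epimer methyl (2R)-2-{[(3S)-3-(benzyloxy)-2,2-dimethylchroman-6-yl]methyl}-3-[4-(benzyloxy)phenyl]-2-chloro-3-oxopropanoate F2. The two are diastereomers because of the chroman stereocentre and are separated by preparative HPLC on a chiral stationary phase. The fallback comes back to the route at 10; F2 is returned to 9 by reductive dechlorination (Zn, AcOH) and chlorinated again.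

3. Step 12. Cleavage of the hindered secondary benzyl ether may be slow, and prolonged exposure could lead to hydrogenolysis of the allylic lactone C5–O bond or reduction of the furanone alkene. The fallback sets out from 17 and reaches 18 directly by Lewis-acid debenzylation with a cation scavenger (BCl3, pentamethylbenzene, CH2Cl2, −78 °C). This removes all three benzyl groups without hydrogen or metal and leaves the methyl ester and lactone intact; no new compound is made (F0).

Further compounds
F1 | step 11 | methyl (2R)-2-{[(3S)-3-(benzyloxy)-2,2-dimethylchroman-6-yl]methyl}-3-[4-(benzyloxy)phenyl]-2-hydroxy-3-oxopropanoate | COC(=O)[C@@](O)(Cc1ccc2OC(C)(C)[C@@H](OCc3ccccc3)Cc2c1)C(=O)c1ccc(OCc2ccccc2)cc1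
F2 | step 7 | methyl (2R)-2-{[(3S)-3-(benzyloxy)-2,2-dimethylchroman-6-yl]methyl}-3-[4-(benzyloxy)phenyl]-2-chloro-3-oxopropanoate | COC(=O)[C@@](Cl)(Cc1ccc2OC(C)(C)[C@@H](OCc3ccccc3)Cc2c1)C(=O)c1ccc(OCc2ccccc2)cc1
F0 | step 12 | none | none
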